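**Strategy.** The dihydropyran is disconnected by a retro hetero-Diels–Alder reaction into a triquinane methylene-1,2-dione and a (Z)-bicyclo[7.2.0]undecenone. The strategy rests on forming the central cyclopentane of the triquinane (ring B: C3a, C3b, C6a, C7, C7a) by an oxa-di-π-methane rearrangement, which in one photochemical operation contracts a cyclohexene ring of a bicyclo[2.2.2]octenone to ring B, closes the ring C ketone by 1,2-acyl shift and sets the methyl-bearing quaternary carbon C3b. The precursor is the intramolecular Diels–Alder adduct of a masked o-benzoquinone from creosol: its OH and OMe carbons become the vicinal oxygenated carbons C5 and C6 of ring C, its para-methyl carbon becomes C3b.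

Key step: step 6

Remark on the stereochemistry: read from the SMILES, the cyclobutane ring-fusion carbons are (1S,9R) in bicyclo[7.2.0]undecane numbering (the antipode of the natural caryophyllenes) and the pyran is cis-fused (H and CH3 on the same side), which corresponds to suprafacial addition to a Z olefin; the terpenoid half is therefore made by synthesis (steps 9 to 13).

Remark on steps 4 and 12: the product configuration written defines the step; in step 4 the ligand enantiomer shown is the one expected to give it, and its antipode is used should the sense of induction prove opposite; in step 12 a calibration run settles the choice of auxiliary enantiomer.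

Locants: the triquinane is numbered as decahydro-1H-cyclopenta[a]pentalene (ring A: C1, C2, C3, C3a, C7a; ring B: C3a, C3b, C6a, C7, C7a; ring C: C3b, C4, C5, C6, C6a). The same locants are used for these atoms in its precursors. The terpenoid half is numbered as bicyclo[7.2.0]undecane.

Step 1
Reactants: 1 2-methoxy-4-methylphenol (creosol)
Product: 2 2-[(dimethylamino)methyl]-6-methoxy-4-methylphenol
Conditions: Me2NH (40% aq.), CH2O (37% aq.), EtOH, 80 °C
Reagents that add atoms: formaldehyde C=O; dimethylamine CNC
Why: Phenolic Mannich reaction; with the para position blocked the iminium ion substitutes the only free position ortho to the hydroxyl group.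

Step 2
Reactants: 2 2-[(dimethylamino)methyl]-6-methoxy-4-methylphenol; 3 diallyl malonate
Product: 6 allyl 8-methoxy-6-methyl-2-oxochromane-3-carboxylate (racemic), via o-quinone methide 4 (not isolated), via malonate adduct 5 (not isolated)
Conditions: o-xylene, 140 °C, N2 sweep
Reagents that add atoms: none
Why: Thermal loss of dimethylamine from the Mannich base gives the o-quinone methide, which is trapped by conjugate (Michael) addition of the malonate, and the phenol then closes the six-membered lactone by transesterification with loss of allyl alcohol.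

Step 3
Reactants: 6 allyl 8-methoxy-6-methyl-2-oxochromane-3-carboxylate
Product: 7 allyl 8-methoxy-3,6-dimethyl-2-oxochromane-3-carboxylate (racemic)
Conditions: MeI, K2CO3, acetone, 25 °C
Reagents that add atoms: iodomethane CI
Why: C-Methylation of the malonate-type (lactone/ester) enolate; the stereocenter formed is racemic and is erased when the enolate is regenerated in step 4.

Step 4
Reactants: 7 allyl 8-methoxy-3,6-dimethyl-2-oxochromane-3-carboxylate
Product: 8 (3S)-3-allyl-8-methoxy-3,6-dimethylchroman-2-one
Conditions: Pd2(dba)3 (5 mol %), (R,R)-ANDEN-phenyl Trost ligand (13 mol %), 1,4-dioxane, 25 °C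
Reagents that add atoms: none
Why: Decarboxylative asymmetric allylic alkylation: zerovalent palladium ionises the allyl ester, loss of CO2 gives the lactone enolate and a chiral allylpalladium complex, and their recombination sets the quaternary center (the future C2 of the triquinane) under ligand control, a reaction type established for 3-substituted dihydrocoumarin allyl esters.

Step 5
Reactants: 8 (3S)-3-allyl-8-methoxy-3,6-dimethylchroman-2-one
Product: 11 methyl 11,11-dimethoxy-3,8-dimethyl-10-oxotricyclo[5.2.2.0(1,5)]undec-8-ene-3-carboxylate (single diastereomer; cyclopentane syn to the C8=C9 bridge; ester cis to H-5), via phenol ester 9 (not isolated), via masked o-benzoquinone 10 (not isolated)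
Conditions: NaOMe, MeOH, 0 to 25 °C; AcOH; PhI(OAc)2, 0 °C; then toluene, 110 °C
Reagents that add atoms: methanol CO
Why: Methanolysis opens the lactone, oxidative dearomatisation by the hypervalent iodine reagent (methanol adding at the methoxy-bearing carbon) gives the 6,6-dimethoxycyclohexa-2,4-dienone, and this undergoes an intramolecular Diels–Alder reaction with the terminal olefin (three-atom tether): the ring carbonyl carbon is a Z substituent of the tethered diene terminus and forces the endo-tether transition state (cyclopentane syn to the new olefinic bridge), while the quaternary center selects the diene face by placing its ester in the less hindered exo position of the forming cyclopentane, so that the configuration of C3a, C7a and C6a follows from C2.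

Step 6
Reactants: 11 methyl 11,11-dimethoxy-3,8-dimethyl-10-oxotricyclo[5.2.2.0(1,5)]undec-8-ene-3-carboxylate
Product: 12 methyl 6,6-dimethoxy-2,3b-dimethyl-5-oxo-3a,4-cyclodecahydro-1H-cyclopenta[a]pentalene-2-carboxylate (cyclopropane C3a–C3b–C4 on the face of ring C; rings A and C anti)
Conditions: hν (λ ≥ 300 nm, Pyrex), acetone (solvent and triplet sensitiser), 25 °C, argon
Reagents that add atoms: none
Why: Triplet-sensitised oxa-di-π-methane rearrangement of the β,γ-unsaturated ketone: the acyl carbon C5 bridges to the olefinic carbon C4, the C3a–C5 bond breaks (1,2-acyl shift) and the resulting 1,3-diradical closes between C3a and C3b. The closest known reaction type is the oxa-di-π-methane rearrangement of bicyclo[2.2.2]oct-5-en-2-ones to tricyclo[3.3.0.0(2,8)]octan-3-ones, the established entry to cis,anti,cis-triquinanes. Ring B closes by radical recombination across the cyclohexene ring C3a–C7a–C7–C6a–C3b–C4, which is thereby contracted to the cyclopentane C3a–C7a–C7–C6a–C3b with C4 extruded into a cyclopropane (3-exo closure), and ring C closes by the acyl migration. The new stereocenters (C3b with the angular methyl, C3a and C4) are fixed by the rigid bicyclic framework, and the anti relation of rings A and C follows from the cyclopentane having been placed syn to the olefinic bridge in step 5. The step needs triplet reactivity (rearrangement) over singlet reactivity (1,3-acyl shift, decarbonylation), which acetone sensitisation secures, and the substrate holds only one β,γ-enone unit.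

Step 7
Reactants: 12 methyl 6,6-dimethoxy-2,3b-dimethyl-5-oxo-3a,4-cyclodecahydro-1H-cyclopenta[a]pentalene-2-carboxylate
Product: 14 methyl 6,6-dimethoxy-2,3b-dimethyl-5-oxodecahydro-1H-cyclopenta[a]pentalene-2-carboxylate (cis,anti,cis; ester on the convex face of ring A), via tributylstannyl enol ether 13 (not isolated)
Conditions: Bu3SnH, AIBN (cat.), toluene, 80 °C; then H2O
Reagents that add atoms: none
Why: Reductive opening of the cyclopropyl ketone: the O-stannyl ketyl radical cleaves the external cyclopropane bond C3a–C4 (best overlap with the ketyl, tertiary radical), and hydrogen-atom transfer to C3a occurs on the face that gives the cis-fused A/B junction, the only low-strain bicyclo[3.3.0]octane.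

Step 8
Reactants: 14 methyl 6,6-dimethoxy-2,3b-dimethyl-5-oxodecahydro-1H-cyclopenta[a]pentalene-2-carboxylate
Product: 16 methyl 4-[(dimethylamino)methyl]-5-hydroxy-2,3b-dimethyl-6-oxo-1,2,3,3a,3b,6,6a,7,7a-nonahydrocyclopenta[a]pentalene-2-carboxylate hydrochloride (enol form of the 5,6-dione), via Mannich base ketal 15 (not isolated)
Conditions: LiN(SiMe3)2, THF, −78 °C; Me2N=CH2 iodide, −78 to 0 °C; then 3 M HCl, THF, 50 °C
Reagents that add atoms: N,N-dimethylmethyleneiminium iodide C=[N+](C)C.[I-]; water O; hydrogen chloride Cl
Why: Only C4 of the ketone can be enolised (C6 is the ketal carbon), so the lithium enolate is aminomethylated there (Mannich reaction), and aqueous acid then hydrolyses the α-keto ketal while the amine is protected as its ammonium salt; the C4 stereocenter is lost in the enol and in step 14.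

Step 9
Reactants: 17 nerol
Product: 18 (2Z)-1-bromo-3,7-dimethylocta-2,6-diene (neryl bromide)
Conditions: PBr3, Et2O, −10 °C
Reagents that add atoms: phosphorus tribromide BrP(Br)Br
Why: Bromination of the primary allylic alcohol (SN2 displacement of the bromophosphite) at low temperature, which preserves the Z olefin.

Step 10
Reactants: 18 (2Z)-1-bromo-3,7-dimethylocta-2,6-diene
Product: 19 ethyl (4Z)-5,9-dimethyldeca-4,8-dienoate
Conditions: EtOAc, LiN(iPr)2, THF, −78 °C; then 18, DMPU, −78 to −20 °C
Reagents that add atoms: ethyl acetate CCOC(C)=O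
Why: SN2 alkylation of the lithium enolate of ethyl acetate by the primary allylic bromide, giving the γ,δ-unsaturated ester without change of olefin geometry.

Step 11
Reactants: 20 trans-2,5-dimethylpyrrolidine
Product: 21 1-(trans-2,5-dimethylpyrrolidin-1-yl)ethan-1-one
Conditions: AcCl, Et3N, CH2Cl2, 0 °C
Reagents that add atoms: acetyl chloride CC(Cl)=O
Why: N-Acylation of the secondary amine with an acid chloride.

Step 12
Reactants: 19 ethyl (4Z)-5,9-dimethyldeca-4,8-dienoate; 21 1-(trans-2,5-dimethylpyrrolidin-1-yl)ethan-1-one, whose handedness is selected for (1R)-23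
Product: 23 ethyl (4Z)-7-[(1R)-2,2-dimethyl-4-oxocyclobutyl]-5-methylhept-4-enoate, via cyclobutaniminium triflate 22 (not isolated)
Conditions: 21, Tf2O, 2,4,6-collidine, ClCH2CH2Cl, 0 °C; 19, 80 °C; then aq. NaHCO3, 25 °C
Reagents that add atoms: water O
Why: Keteniminium–olefin [2+2] cycloaddition: the amide is dehydrated to the keteniminium salt, whose iminium carbon bonds to the CH carbon of the more accessible terminal trisubstituted olefin and whose CH2 bonds to the CMe2 carbon, the C2-symmetric pyrrolidine differentiating the olefin faces to set the ring stereocenter, and hydrolysis of the cyclobutaniminium salt gives the cyclobutanone.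

Step 13
Reactants: 23 ethyl (4Z)-7-[(1R)-2,2-dimethyl-4-oxocyclobutyl]-5-methylhept-4-enoate
Product: 26 (1S,4Z,9R)-4,11,11-trimethylbicyclo[7.2.0]undec-4-en-8-one (trans-fused), via ethyl enol ether 24 (not isolated), via cis-fused ketone 25 (not isolated)
Conditions: TiCl3, LiAlH4, Et3N, DME, reflux, syringe-pump addition (high dilution); then 2 M HCl, THF, 40 °C
Reagents that add atoms: water O
Why: Titanium-induced intramolecular ketone–ester coupling (McMurry-type reaction) closes the nine-membered ring as a cyclic enol ether, aqueous acid hydrolyses it to the ketone and equilibrates C9 through the enol to the more stable trans-fused bicyclo[7.2.0] system, while C1 (not enolisable in the product) keeps its configuration.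

Step 14
Reactants: 16 methyl 4-[(dimethylamino)methyl]-5-hydroxy-2,3b-dimethyl-6-oxo-nonahydrocyclopenta[a]pentalene-2-carboxylate hydrochloride; 26 (1S,4Z,9R)-4,11,11-trimethylbicyclo[7.2.0]undec-4-en-8-one
Product: 28 hetero-Diels–Alder adduct (methyl ester of the target carrying a ring ketone in place of the exocyclic methylene; cis-fused pyran), via methylene dione 27 (not isolated)
Conditions: iPr2NEt (1.2 equiv), 26 (3 equiv), toluene, 90 °C, N2 sweep
Reagents that add atoms: none
Why: Base liberates the Mannich base, which loses dimethylamine (retro-Michael) to the s-cis-locked 4-methylidene-5,6-dione; its enone unit (O=C5–C4=CH2), made electron-poor by the adjacent C6 carbonyl, undergoes an inverse-electron-demand oxa-Diels–Alder reaction with the only olefin of 26, oxygen bonding to the methyl-bearing olefinic carbon, suprafacial addition to the Z olefin giving the cis ring fusion and attack on the face opposite the gem-dimethyl-bearing cyclobutane carbon setting the two new centers.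

Step 15
Reactants: 28 hetero-Diels–Alder adduct (ring ketone, methyl ester)
Product: 29 methyl ester of the target
Conditions: Ph3PCH3Br, KOtBu, THF, 0 to 25 °C
Reagents that add atoms: methyltriphenylphosphonium bromide C[P+](c1ccccc1)(c1ccccc1)c1ccccc1.[Br-]
Why: Wittig methylenation; the unhindered saturated ring ketone reacts in preference to the conjugated, fully flanked C6 ketone and to the ester, and the enolisable centers next to both ketones already have their thermodynamically preferred configuration.

Step 16
Reactants: 29 methyl ester of the target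
Product: 30 target acid (CNP0483070.2)
Conditions: LiOH·H2O, THF/MeOH/H2O, 50 °C; then 1 M HCl to pH 4, 0 °C
Reagents that add atoms: lithium hydroxide [Li+].[OH-]
Why: Saponification of the methyl ester, which lies on the convex face of ring A; the enol ether is part of an α-alkoxy enone and should survive the mild acidification.

**Compound list**

1 | 2-methoxy-4-methylphenol (creosol) | COc1cc(C)ccc1O | starting material
2 | 2-[(dimethylamino)methyl]-6-methoxy-4-methylphenol | CN(C)Cc1cc(C)cc(OC)c1O | intermediate
3 | diallyl malonate | C=CCOC(=O)CC(=O)OCC=C | starting material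
4 | 2-methoxy-4-methyl-6-methylidenecyclohexa-2,4-dien-1-one (o-quinone methide) | C=C1C=C(C)C=C(OC)C1=O | intermediate
5 | diallyl 2-(2-hydroxy-3-methoxy-5-methylbenzyl)malonate | COc1cc(C)cc(CC(C(=O)OCC=C)C(=O)OCC=C)c1O | intermediate
6 | allyl 8-methoxy-6-methyl-2-oxochromane-3-carboxylate (racemic) | COc1cc(C)cc2CC(C(=O)OCC=C)C(=O)Oc12 | intermediate
7 | allyl 8-methoxy-3,6-dimethyl-2-oxochromane-3-carboxylate (racemic) | COc1cc(C)cc2CC(C)(C(=O)OCC=C)C(=O)Oc12 | intermediate
8 | (3S)-3-allyl-8-methoxy-3,6-dimethylchroman-2-one | COc1cc(C)cc2c1OC(=O)[C@@](C)(CC=C)C2 | intermediate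
9 | methyl (2S)-2-(2-hydroxy-3-methoxy-5-methylbenzyl)-2-methylpent-4-enoate | COc1cc(C)cc(C[C@@](C)(C(=O)OC)CC=C)c1O | intermediate
10 | methyl (2S)-2-[(5,5-dimethoxy-3-methyl-6-oxocyclohexa-1,3-dien-1-yl)methyl]-2-methylpent-4-enoate (masked o-benzoquinone) | O=C1C(OC)(OC)C=C(C)C=C1C[C@@](C)(C(=O)OC)CC=C | intermediate
11 | methyl 11,11-dimethoxy-3,8-dimethyl-10-oxotricyclo[5.2.2.0(1,5)]undec-8-ene-3-carboxylate (cyclopentane syn to the olefinic bridge, ester cis to H-5) | O=C1C(OC)(OC)[C@H]2C(C)=C[C@@]13C[C@@](C)(C(=O)OC)C[C@@H]3C2 | intermediate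
12 | methyl 6,6-dimethoxy-2,3b-dimethyl-5-oxo-3a,4-cyclodecahydro-1H-cyclopenta[a]pentalene-2-carboxylate (cyclopropyl ketone, rings A and C anti) | [C@@H]14C(=O)C(OC)(OC)[C@@H]2C[C@H]3C[C@](C)(C(=O)OC)C[C@@]34[C@]12C | intermediate
13 | tributylstannyl enol ether of 14 (C4=C5 enolate, cis,anti,cis) | C1=C(O[Sn](CCCC)(CCCC)CCCC)C(OC)(OC)[C@@H]2C[C@H]3C[C@](C)(C(=O)OC)C[C@H]3[C@]12C | intermediate
14 | methyl 6,6-dimethoxy-2,3b-dimethyl-5-oxodecahydro-1H-cyclopenta[a]pentalene-2-carboxylate (cis,anti,cis; ester cis to H-3a and H-7a) | C1C(=O)C(OC)(OC)[C@@H]2C[C@H]3C[C@](C)(C(=O)OC)C[C@H]3[C@]12C | intermediate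
15 | methyl 4-[(dimethylamino)methyl]-6,6-dimethoxy-2,3b-dimethyl-5-oxodecahydro-1H-cyclopenta[a]pentalene-2-carboxylate (C4 epimers) | CN(C)CC1C(=O)C(OC)(OC)[C@@H]2C[C@H]3C[C@](C)(C(=O)OC)C[C@H]3[C@]12C | intermediate
16 | methyl 4-[(dimethylamino)methyl]-5-hydroxy-2,3b-dimethyl-6-oxo-1,2,3,3a,3b,6,6a,7,7a-nonahydrocyclopenta[a]pentalene-2-carboxylate hydrochloride | Cl.CN(C)CC1=C(O)C(=O)[C@@H]2C[C@H]3C[C@](C)(C(=O)OC)C[C@H]3[C@]12C | intermediate
17 | nerol, (2Z)-3,7-dimethylocta-2,6-dien-1-ol | CC(C)=CCC/C(C)=C\CO | starting material
18 | (2Z)-1-bromo-3,7-dimethylocta-2,6-diene | CC(C)=CCC/C(C)=C\CBr | intermediate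
19 | ethyl (4Z)-5,9-dimethyldeca-4,8-dienoate | CCOC(=O)CC/C=C(C)\CCC=C(C)C | intermediate
20 | trans-2,5-dimethylpyrrolidine (single enantiomer; auxiliary stereochemistry not shown in 20 to 22) | CC1CCC(C)N1 | starting material
21 | 1-(trans-2,5-dimethylpyrrolidin-1-yl)ethan-1-one | CC(=O)N1C(C)CCC1C | intermediate
22 | cyclobutaniminium triflate of 23 (N-cyclobutylidene-trans-2,5-dimethylpyrrolidinium salt) | CCOC(=O)CC/C=C(C)\CC[C@H]1C(=[N+]2C(C)CCC2C)CC1(C)C.[O-]S(=O)(=O)C(F)(F)F | intermediate
23 | ethyl (4Z)-7-[(1R)-2,2-dimethyl-4-oxocyclobutyl]-5-methylhept-4-enoate | CCOC(=O)CC/C=C(C)\CC[C@H]1C(=O)CC1(C)C | intermediate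
24 | (4Z)-8-ethoxy-4,11,11-trimethylbicyclo[7.2.0]undeca-4,8-diene (C1 as in 23) | CCOC1=C2CC(C)(C)[C@H]2CC/C(C)=C\CC1 | intermediate
25 | (1S,4Z,9S)-4,11,11-trimethylbicyclo[7.2.0]undec-4-en-8-one (cis-fused) | O=C1CC/C=C(C)\CC[C@H]2[C@@H]1CC2(C)C | intermediate
26 | (1S,4Z,9R)-4,11,11-trimethylbicyclo[7.2.0]undec-4-en-8-one (trans-fused) | O=C1CC/C=C(C)\CC[C@H]2[C@H]1CC2(C)C | intermediate
27 | methyl 2,3b-dimethyl-4-methylidene-5,6-dioxodecahydro-1H-cyclopenta[a]pentalene-2-carboxylate (cis,anti,cis) | C=C1C(=O)C(=O)[C@@H]2C[C@H]3C[C@](C)(C(=O)OC)C[C@H]3[C@]12C | intermediate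
28 | hetero-Diels–Alder adduct: methyl ester of the target with C=O in place of the exocyclic C=CH2 (cis-fused pyran, trans-fused cyclobutane) | O=C1CC[C@H]2CC3=C(O[C@@]2(C)CC[C@H]2[C@H]1CC2(C)C)C(=O)[C@@H]1C[C@H]2C[C@](C)(C(=O)OC)C[C@H]2[C@]31C | intermediate
29 | methyl ester of the target | C=C1CC[C@H]2CC3=C(O[C@@]2(C)CC[C@H]2[C@H]1CC2(C)C)C(=O)[C@@H]1C[C@H]2C[C@](C)(C(=O)OC)C[C@H]2[C@]31C | intermediate
30 | target acid (CNP0483070.2) | C=C1CC[C@H]2CC3=C(O[C@@]2(C)CC[C@H]2[C@H]1CC2(C)C)C(=O)[C@@H]1C[C@H]2C[C@](C)(C(=O)O)C[C@H]2[C@]31C | target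

**Step count and risks**

Total step count: 16. Longest linear sequence: 11 steps (steps 1 to 8, then 14 to 16).

The three steps most likely to fail:

Step 5. The quaternary center may discriminate the two diene faces poorly (methyl versus ester in the forming cyclopentane), giving the diastereomer with the mirror-image bicyclic core, and the masked o-benzoquinone may dimerise before it cyclises. The fallback enlarges the stereocontrolling group and sets out from 8. Reduction with LiAlH4 should give (2S)-2-(2-hydroxy-3-methoxy-5-methylbenzyl)-2-methylpent-4-en-1-ol F1. Selective silylation of the primary hydroxyl (tBuPh2SiCl, imidazole) should give 2-{(2S)-2-[(tert-butyldiphenylsilyloxy)methyl]-2-methylpent-4-enyl}-6-methoxy-4-methylphenol F2. The same dearomatisation and cycloaddition (PhI(OAc)2, MeOH, then toluene, 110 °C) should now place the much larger silyloxymethyl group exo and give the silyl ether analogue of 11 F3. Desilylation (Bu4NF) to the primary alcohol analogue of 11 F4, oxidation (TEMPO, NaOCl, then NaClO2) to the carboxylic acid corresponding to 11 F5, and esterification with Me3SiCHN2 bring the route back to 11.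

Step 12. The auxiliary may give low enantiofacial discrimination, the keteniminium salt may also attack the internal olefin, and the center next to the iminium carbon may epimerise during hydrolysis. The fallback replaces asymmetric induction by resolution and sets out from 19. Dichloroketene cycloaddition (Cl3CCOCl, Zn–Cu couple, Et2O) should give racemic ethyl (4Z)-7-(3,3-dichloro-2,2-dimethyl-4-oxocyclobutyl)-5-methylhept-4-enoate F6, and dechlorination (Zn, AcOH) the racemic cyclobutanone, ethyl (4Z)-7-(2,2-dimethyl-4-oxocyclobutyl)-5-methylhept-4-enoate F7. Addition of lithiated (S)-N,S-dimethyl-S-phenylsulfoximine at −78 °C gives diastereomeric β-hydroxy sulfoximines, which are separated by chromatography. Thermolysis (toluene, 110 °C) of the β-hydroxy sulfoximine adduct of the (R)-ketone F8 returns the route to 23.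

Step 14. The transient methylene dione may be consumed by dimerisation or by aldol or Michael reaction with the enolisable ring ketone of 26 before it cycloadds, and facial selectivity on the flexible Z-cyclononene may be incomplete. The fallback changes the order of methylenation and cycloaddition and sets out from 26. Wittig methylenation (Ph3PCH3Br, KOtBu, THF) should give (1S,4Z,9R)-4,11,11-trimethyl-8-methylidenebicyclo[7.2.0]undec-4-ene F9, a hydrocarbon without enolisable positions. It is heated in excess with 16 and iPr2NEt in toluene at 100 °C, so that the cycloaddition gives 29 directly and the route is rejoined at 29; any adduct from the exocyclic methylene is removed by chromatography.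

Further compounds
F1 | step 5 | (2S)-2-(2-hydroxy-3-methoxy-5-methylbenzyl)-2-methylpent-4-en-1-ol | COc1cc(C)cc(C[C@@](C)(CO)CC=C)c1O
F2 | step 5 | 2-{(2S)-2-[(tert-butyldiphenylsilyloxy)methyl]-2-methylpent-4-enyl}-6-methoxy-4-methylphenol | COc1cc(C)cc(C[C@@](C)(CO[Si](c2ccccc2)(c2ccccc2)C(C)(C)C)CC=C)c1O
F3 | step 5 | silyl ether analogue of 11 (CH2OSi(tBu)Ph2 in place of CO2Me) | O=C1C(OC)(OC)[C@H]2C(C)=C[C@@]13C[C@@](C)(CO[Si](c4ccccc4)(c4ccccc4)C(C)(C)C)C[C@@H]3C2
F4 | step 5 | primary alcohol analogue of 11 (CH2OH in place of CO2Me) | O=C1C(OC)(OC)[C@H]2C(C)=C[C@@]13C[C@@](C)(CO)C[C@@H]3C2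
F5 | step 5 | carboxylic acid corresponding to 11 | O=C1C(OC)(OC)[C@H]2C(C)=C[C@@]13C[C@@](C)(C(=O)O)C[C@@H]3C2
F6 | step 12 | ethyl (4Z)-7-(3,3-dichloro-2,2-dimethyl-4-oxocyclobutyl)-5-methylhept-4-enoate (racemic) | CCOC(=O)CC/C=C(C)\CCC1C(=O)C(Cl)(Cl)C1(C)C
F7 | step 12 | ethyl (4Z)-7-(2,2-dimethyl-4-oxocyclobutyl)-5-methylhept-4-enoate (racemic) | CCOC(=O)CC/C=C(C)\CCC1C(=O)CC1(C)C
F8 | step 12 | β-hydroxy sulfoximine adduct of the (R)-ketone with (S)-N,S-dimethyl-S-phenylsulfoximine | CCOC(=O)CC/C=C(C)\CC[C@H]1C(O)(C[S@@](=O)(=NC)c2ccccc2)CC1(C)C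
F9 | step 14 | (1S,4Z,9R)-4,11,11-trimethyl-8-methylidenebicyclo[7.2.0]undec-4-ene | C=C1CC/C=C(C)\CC[C@H]2[C@H]1CC2(C)C
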